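The route rests on disconnecting the C1–C2 bond of the 3-methyl-1,2-dihydronaphthalen-1-ol ring. This ring carries a β-hydroxy ketone (C1–OH, C2–acetyl) next to the C3=C4 styrene bond, the retron of an aldol between an aryl aldehyde (C1) and the α-carbon of an aryl-conjugated dienamine (C2), as in polyketide cyclisation. An (R)-proline-catalysed intramolecular aldol closes this ring last and sets both stereocentres in one operation. Its precursor is an open biaryl: the complete nepodin-type naphthalene joined to a salicylaldehyde that bears a 2-methyl-4-oxopent-2-enyl chain ortho to the formyl group. The naphthalene comes from a toluate-anion annulation; the biaryl from a Suzuki coupling.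

Key step: step 10

Remark: the target is read as the trans-(1S,2R) β-hydroxy ketone; because it can lose water to a naphthalene, all phenols are freed before the ring closure and no step follows it.

Step 1
Reactants: 1 2-bromo-5-methylphenol
Product: 2 3-bromo-2-hydroxy-6-methylbenzaldehyde
Conditions: MgCl2, Et3N, (CH2O)n, THF, reflux; aq. HCl
Reagents that add atoms: paraformaldehyde (as formaldehyde) C=O
Why: Magnesium-phenoxide-directed ortho-formylation (Casnati–Skattebøl) is specific for the position ortho to OH, and C6 is the only free ortho carbon of 1.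

Step 2
Reactants: 2 3-bromo-2-hydroxy-6-methylbenzaldehyde
Product: 3 3-bromo-2-hydroxy-6-methylbenzoic acid
Conditions: NaClO2, NaH2PO4, 2-methylbut-2-ene, t-BuOH/H2O, rt
Reagents that add atoms: sodium chlorite [Na+].[O-]Cl=O
Why: Pinnick oxidation converts the aldehyde into the acid without touching the aryl bromide, the alkene scavenger removing hypochlorite before it can chlorinate the phenol ring.

Step 3
Reactants: 3 3-bromo-2-hydroxy-6-methylbenzoic acid
Product: 4 methyl 3-bromo-2-methoxy-6-methylbenzoate
Conditions: MeI (excess), K2CO3, DMF, 40 °C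
Reagents that add atoms: iodomethane CI
Why: SN2 O-alkylation methylates the carboxylate and the phenoxide in one operation and gives an o-toluate that can be deprotonated at its benzylic methyl group.

Step 4
Reactants: 4 methyl 3-bromo-2-methoxy-6-methylbenzoate; 5 (E)-4-methoxypent-3-en-2-one
Product: 7 1-(7-bromo-1-hydroxy-8-methoxy-3-methylnaphthalen-2-yl)ethan-1-one, via enone ester 6 (not isolated)
Conditions: LDA, THF, −78 °C; then 5, −78 °C to rt; aq. NH4Cl/HCl
Reagents that add atoms: none
Why: Lateral lithiation gives the benzylic toluate anion, which should add 1,4 to the vinylogous ester 5 and expel methoxide to give enone 6, whose dienolate closes the ring by intramolecular Claisen (Dieckmann-type) acylation at its α-carbon before the keto form tautomerises to the naphthol (tandem Michael–Dieckmann annulation).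

Step 5
Reactants: 8 5-bromo-2-iodophenol
Product: 9 6-bromo-2-hydroxy-3-iodobenzaldehyde
Conditions: MgCl2, Et3N, (CH2O)n, MeCN, reflux; aq. HCl
Reagents that add atoms: paraformaldehyde (as formaldehyde) C=O
Why: The same magnesium-mediated ortho-formylation can only reach C6 of 8, the single free position ortho to OH, which places the formyl group between the hydroxyl and the bromine.

Step 6
Reactants: 7 1-(7-bromo-1-hydroxy-8-methoxy-3-methylnaphthalen-2-yl)ethan-1-one; 9 6-bromo-2-hydroxy-3-iodobenzaldehyde
Product: 11 3-(7-acetyl-8-hydroxy-1-methoxy-6-methylnaphthalen-2-yl)-6-bromo-2-hydroxybenzaldehyde, via naphthyl boronate 10 (not isolated)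
Conditions: B2pin2, Pd(dppf)Cl2, KOAc, dioxane, 90 °C; then 9, aq. K3PO4, 60 °C
Reagents that add atoms: bis(pinacolato)diboron CC1(C)OB(OC1(C)C)B1OC(C)(C)C(C)(C)O1 (boron of intermediate 10 only)
Why: Miyaura borylation of the aryl bromide is followed in the same flask by Suzuki–Miyaura coupling, in which oxidative addition to the C–I bond of 9 should be much faster than to its C–Br bond, so the bromide is kept for step 8.

Step 7
Reactants: 11 3-(7-acetyl-8-hydroxy-1-methoxy-6-methylnaphthalen-2-yl)-6-bromo-2-hydroxybenzaldehyde
Product: 12 3-(7-acetyl-1,8-dihydroxy-6-methylnaphthalen-2-yl)-6-bromo-2-hydroxybenzaldehyde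
Conditions: BBr3, CH2Cl2, −78 to 0 °C; H2O
Reagents that add atoms: none
Why: Lewis-acid ether cleavage, in which boron bound at the neighbouring peri oxygen activates the methoxy group for SN2 demethylation by bromide, is done here because no alkene or aldol-prone side chain is present yet.

Step 8
Reactants: 12 3-(7-acetyl-1,8-dihydroxy-6-methylnaphthalen-2-yl)-6-bromo-2-hydroxybenzaldehyde; 13 tributyl(2-methylprop-2-en-1-yl)stannane
Product: 14 3-(7-acetyl-1,8-dihydroxy-6-methylnaphthalen-2-yl)-2-hydroxy-6-(2-methylprop-2-en-1-yl)benzaldehyde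
Conditions: Pd(PPh3)4, DMF, 90 °C
Reagents that add atoms: none
Why: Stille coupling of the aryl bromide, activated by the ortho formyl group, runs without base and should tolerate the free phenols and the aldehyde, and the symmetrical methallyl group makes α- and γ-transfer equivalent.

Step 9
Reactants: 14 3-(7-acetyl-1,8-dihydroxy-6-methylnaphthalen-2-yl)-2-hydroxy-6-(2-methylprop-2-en-1-yl)benzaldehyde; 15 but-3-en-2-one
Product: 16 3-(7-acetyl-1,8-dihydroxy-6-methylnaphthalen-2-yl)-2-hydroxy-6-[(2E)-2-methyl-4-oxopent-2-en-1-yl]benzaldehyde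
Conditions: Hoveyda–Grubbs II (10 mol %), 15 (excess), CH2Cl2, 40 °C
Reagents that add atoms: none
Why: Olefin cross-metathesis of the 1,1-disubstituted alkene with the enone should give the trisubstituted (E)-enone under neutral conditions, so that aldehyde and enolisable ketone first meet without acid or base, and the alkene geometry is erased in step 10.

Step 10
Reactants: 16 3-(7-acetyl-1,8-dihydroxy-6-methylnaphthalen-2-yl)-2-hydroxy-6-[(2E)-2-methyl-4-oxopent-2-en-1-yl]benzaldehyde
Product: 18 1-[(1S,2R)-7-(7-acetyl-1,8-dihydroxy-6-methylnaphthalen-2-yl)-1,8-dihydroxy-3-methyl-1,2-dihydronaphthalen-2-yl]ethan-1-one, via proline dienamine 17 (not isolated)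
Conditions: (R)-proline (30 mol %), DMSO, 0.02 M, rt
Reagents that add atoms: none
Why: (R)-Proline should condense with the side-chain ketone to an iminium ion, whose deprotonation at the benzylic γ-carbon (C4) gives the aryl-conjugated dienamine 17; its α-carbon (C2) then adds to the ortho formyl carbon (C1) and hydrolysis releases 18 and the catalyst. The closest known reaction type is the proline-catalysed intramolecular enolexo aldol, here run through a dienamine as in α-selective dienamine catalysis. The ring closes in the 6-(enolexo)-exo-trig mode. C2 is set by the dienamine face held anti to the carboxylic acid of (R)-proline, and C1 by hydrogen-bond delivery of the aldehyde with its aryl group pseudo-equatorial, which gives the anti (trans) aldol predicted as (1S,2R) by the accepted enamine–carboxylic acid transition-state model (mirror image of the L-proline outcome); the trans isomer should also be favoured at equilibrium because C2 can epimerise. The step needs α- rather than γ-attack and reaction of the side-chain ketone only: ring size secures the first (γ-attack would give a four-membered ring, the methyl-side enamine an eight-membered one), and the chelated, doubly ortho-substituted naphthyl acetyl group should not form an enamine. The C3=C4 geometry needed for closure is reached by iminium–dienamine equilibration, and neutral conditions at room temperature are chosen to hold back loss of water to the naphthalene.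

Compound list
1 | 2-bromo-5-methylphenol | Cc1ccc(Br)c(O)c1 | starting material
2 | 3-bromo-2-hydroxy-6-methylbenzaldehyde | Cc1ccc(Br)c(O)c1C=O | intermediate
3 | 3-bromo-2-hydroxy-6-methylbenzoic acid | Cc1ccc(Br)c(O)c1C(=O)O | intermediate
4 | methyl 3-bromo-2-methoxy-6-methylbenzoate | COC(=O)c1c(C)ccc(Br)c1OC | intermediate
5 | (E)-4-methoxypent-3-en-2-one | CO/C(C)=C/C(C)=O | starting material
6 | methyl 3-bromo-2-methoxy-6-[(2E)-2-methyl-4-oxopent-2-en-1-yl]benzoate (not isolated) | COC(=O)c1c(C/C(C)=C/C(C)=O)ccc(Br)c1OC | intermediate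
7 | 1-(7-bromo-1-hydroxy-8-methoxy-3-methylnaphthalen-2-yl)ethan-1-one | CC(=O)c1c(C)cc2ccc(Br)c(OC)c2c1O | intermediate
8 | 5-bromo-2-iodophenol | Oc1cc(Br)ccc1I | starting material
9 | 6-bromo-2-hydroxy-3-iodobenzaldehyde | O=Cc1c(Br)ccc(I)c1O | intermediate
10 | 1-[1-hydroxy-8-methoxy-3-methyl-7-(4,4,5,5-tetramethyl-1,3,2-dioxaborolan-2-yl)naphthalen-2-yl]ethan-1-one (not isolated) | CC(=O)c1c(C)cc2ccc(B3OC(C)(C)C(C)(C)O3)c(OC)c2c1O | intermediate
11 | 3-(7-acetyl-8-hydroxy-1-methoxy-6-methylnaphthalen-2-yl)-6-bromo-2-hydroxybenzaldehyde | CC(=O)c1c(C)cc2ccc(-c3ccc(Br)c(C=O)c3O)c(OC)c2c1O | intermediate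
12 | 3-(7-acetyl-1,8-dihydroxy-6-methylnaphthalen-2-yl)-6-bromo-2-hydroxybenzaldehyde | CC(=O)c1c(C)cc2ccc(-c3ccc(Br)c(C=O)c3O)c(O)c2c1O | intermediate
13 | tributyl(2-methylprop-2-en-1-yl)stannane | CCCC[Sn](CCCC)(CCCC)CC(C)=C | starting material
14 | 3-(7-acetyl-1,8-dihydroxy-6-methylnaphthalen-2-yl)-2-hydroxy-6-(2-methylprop-2-en-1-yl)benzaldehyde | CC(=O)c1c(C)cc2ccc(-c3ccc(CC(C)=C)c(C=O)c3O)c(O)c2c1O | intermediate
15 | but-3-en-2-one | CC(=O)C=C | starting material
16 | 3-(7-acetyl-1,8-dihydroxy-6-methylnaphthalen-2-yl)-2-hydroxy-6-[(2E)-2-methyl-4-oxopent-2-en-1-yl]benzaldehyde | CC(=O)c1c(C)cc2ccc(-c3ccc(C/C(C)=C/C(C)=O)c(C=O)c3O)c(O)c2c1O | intermediate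
17 | (2R)-1-[(2E,4Z)-5-[4-(7-acetyl-1,8-dihydroxy-6-methylnaphthalen-2-yl)-2-formyl-3-hydroxyphenyl]-4-methylpenta-2,4-dien-2-yl]pyrrolidine-2-carboxylic acid (not isolated) | C/C(=C\C(C)=C/c1ccc(-c2ccc3cc(C)c(C(C)=O)c(O)c3c2O)c(O)c1C=O)N1CCC[C@@H]1C(=O)O | intermediate
18 | 1-[(1S,2R)-7-(7-acetyl-1,8-dihydroxy-6-methylnaphthalen-2-yl)-1,8-dihydroxy-3-methyl-1,2-dihydronaphthalen-2-yl]ethan-1-one | CC(=O)c1c(C)cc2ccc(-c3ccc4c(c3O)[C@@H](O)[C@H](C(C)=O)C(C)=C4)c(O)c2c1O | target

Total step count: 10. Longest linear sequence: 9 steps (steps 1, 2, 3, 4, 6, 7, 8, 9, 10).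

Steps most likely to fail

1. Step 10. Facial control may be eroded if the salicylaldehyde ties up the catalyst as an N,O-acetal or iminium ion, and the aldol product may lose water and aromatise during the reaction. Fallback: setting out from 16, the ring would be closed without asymmetric induction by soft enolisation (MgBr2·OEt2, i-Pr2NEt, CH2Cl2, −20 °C), in which the chelated magnesium aldolate should be protected from β-elimination. This should give the trans aldol as a 1:1 mixture of 18 and its enantiomer, 1-[(1R,2S)-7-(7-acetyl-1,8-dihydroxy-6-methylnaphthalen-2-yl)-1,8-dihydroxy-3-methyl-1,2-dihydronaphthalen-2-yl]ethan-1-one F1. Preparative chromatography on a chiral stationary phase would then separate F1 and return to the route at 18.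

2. Step 9. The hindered 1,1-disubstituted alkene may turn over slowly, and ruthenium hydride species may move its double bond into conjugation with the arene, which ends productive metathesis. Fallback: the side chain would be brought in at the ketone oxidation level but masked. Mesityl oxide would be converted by deconjugative ketalisation (ethylene glycol, TsOH, Dean–Stark) into 2-methyl-2-(2-methylprop-2-en-1-yl)-1,3-dioxolane F2. Setting out from 12, a Heck reaction with F2 (Pd(OAc)2, P(o-tol)3, K2CO3, DMF, 90 °C) should give mainly 3-(7-acetyl-1,8-dihydroxy-6-methylnaphthalen-2-yl)-2-hydroxy-6-[(1E)-2-methyl-3-(2-methyl-1,3-dioxolan-2-yl)prop-1-en-1-yl]benzaldehyde F3, with no enolisable ketone present during the basic, hot step. Mild hydrolysis (PPTS, acetone/H2O, rt) would release 3-(7-acetyl-1,8-dihydroxy-6-methylnaphthalen-2-yl)-2-hydroxy-6-[(1E)-2-methyl-4-oxopent-1-en-1-yl]benzaldehyde F4. Under the conditions of step 10, F4 and its alkene isomers should converge on dienamine 17 through iminium–dienamine equilibration, where the fallback rejoins the route.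

3. Step 4. Proton transfer from enone 5 to the toluate anion, or 1,2-addition to its carbonyl group, may compete with the conjugate addition–elimination. Fallback: setting out from 4, the benzylic anion (LDA, THF, −78 °C) would be acylated with N-methoxy-N-methylacetamide to give methyl 3-bromo-2-methoxy-6-(2-oxopropyl)benzoate F5. Enol lactonisation (TsOH, toluene, reflux) would give 7-bromo-8-methoxy-3-methyl-1H-isochromen-1-one F6. Treatment with the lithium enolate of acetone (THF, −78 °C to rt, then aq. HCl) should open the lactone by Claisen acylation and close the carbocycle by intramolecular aldol condensation, which returns to the route at 7.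

Further compounds
F1 | step 10 | 1-[(1R,2S)-7-(7-acetyl-1,8-dihydroxy-6-methylnaphthalen-2-yl)-1,8-dihydroxy-3-methyl-1,2-dihydronaphthalen-2-yl]ethan-1-one | CC(=O)c1c(C)cc2ccc(-c3ccc4c(c3O)[C@H](O)[C@@H](C(C)=O)C(C)=C4)c(O)c2c1O
F2 | step 9 | 2-methyl-2-(2-methylprop-2-en-1-yl)-1,3-dioxolane | CC(=C)CC1(C)OCCO1
F3 | step 9 | 3-(7-acetyl-1,8-dihydroxy-6-methylnaphthalen-2-yl)-2-hydroxy-6-[(1E)-2-methyl-3-(2-methyl-1,3-dioxolan-2-yl)prop-1-en-1-yl]benzaldehyde | CC(=O)c1c(C)cc2ccc(-c3ccc(/C=C(\C)CC4(C)OCCO4)c(C=O)c3O)c(O)c2c1O
F4 | step 9 | 3-(7-acetyl-1,8-dihydroxy-6-methylnaphthalen-2-yl)-2-hydroxy-6-[(1E)-2-methyl-4-oxopent-1-en-1-yl]benzaldehyde | CC(=O)c1c(C)cc2ccc(-c3ccc(/C=C(\C)CC(C)=O)c(C=O)c3O)c(O)c2c1O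
F5 | step 4 | methyl 3-bromo-2-methoxy-6-(2-oxopropyl)benzoate | COC(=O)c1c(CC(C)=O)ccc(Br)c1OC
F6 | step 4 | 7-bromo-8-methoxy-3-methyl-1H-isochromen-1-one | Cc1cc2ccc(Br)c(OC)c2c(=O)o1
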